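**Retrosynthetic overview**
1. Target 19 comes from hexaacetate 18 by global deacetylation. The 3-OH of 18 comes from a one-sided Rubottom oxidation of the C2-symmetric (2S,2''S)-bis-flavanone 15 (both halves share the same C2 geometry).
2. 15 is cut at both C2–C1' bonds: a two-fold enantioselective photo-HAT/nickel radical C–H arylation of chromanone 9 with dibromobiaryl 13 (key step, sets both C2 centres).
3. 13 comes from 4-bromophenol (ortho-iodination, acetylation, Ullmann homocoupling). 9 comes from resorcinol (C–H borylation/oxidation to the phloroglucinol pattern) and 3-chloropropanoic acid.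
4. Ring order: ring A is oxygenated first, ring C is closed on it (chromanone), the B–B biaryl is made separately, and the two B rings are joined to the two C rings last.

Assumption: the 2,2'-dihydroxybiaryl axis is configurationally labile, so only C2 of the flavanone half (S) and C2/C3 of the dihydroflavonol half (R,R, trans) need control.

**Route**

Step 1
Reactants: 1 resorcinol
Product: 2 1,3-bis(tert-butyldimethylsilyloxy)benzene
Conditions: TBSCl (2.2 equiv), imidazole, DMF, rt
Reagents that add atoms: tert-butyldimethylsilyl chloride, CC(C)(C)[Si](C)(C)Cl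
Why: Standard imidazole-promoted silylation of both phenols gives a lipophilic arene whose bulky OTBS groups leave C5 as the only unhindered C–H for the next step.

Step 2
Reactants: 2 1,3-bis(tert-butyldimethylsilyloxy)benzene
Product: 4 3,5-bis(tert-butyldimethylsilyloxy)phenol, via aryl boronate 3 (not isolated)
Conditions: [Ir(OMe)(cod)]2 (1.5 mol%), dtbpy (3 mol%), B2pin2 (1.0 equiv), hexane, 60 °C; then KHSO5 (as 2KHSO5·KHSO4·K2SO4), acetone/H2O, 0 °C, 10 min
Reagents that add atoms: bis(pinacolato)diboron, CC1(C)OB(OC1(C)C)B1OC(C)(C)C(C)(C)O1 (boron only in 3); potassium peroxymonosulfate, [K+].[O-]S(=O)(=O)OO (the new phenol oxygen)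
Why: Iridium-catalysed aromatic C–H borylation is sterically controlled and so occurs only at C5 (meta to both OTBS groups), and the C–B bond is then oxidised in the same pot to C–OH at the same position (one-pot C–H borylation/oxidation).

Step 3
Reactants: 4 3,5-bis(tert-butyldimethylsilyloxy)phenol; 5 3-chloropropanoic acid
Product: 8 5,7-dihydroxychroman-4-one, via phloroglucinol 6 (not isolated), via chloroketone 7 (not isolated)
Conditions: CF3SO3H, 80 °C, 1 h; pour on ice, extract; crude in 2 M NaOH, 0 °C to rt; then HCl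
Reagents that add atoms: none
Why: Triflic acid strips the silyl groups and promotes Friedel–Crafts acylation of the symmetric phloroglucinol (all three ring positions equivalent, mono-acylation because the aryl ketone is deactivated), and the ortho-phenoxide then displaces chloride in a 6-exo-tet intramolecular Williamson etherification to close ring C.

Step 4
Reactants: 8 5,7-dihydroxychroman-4-one
Product: 9 5,7-diacetoxychroman-4-one
Conditions: Ac2O, pyridine, DMAP (cat.), CH2Cl2, rt
Reagents that add atoms: acetic anhydride, CC(=O)OC(C)=O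
Why: Acylation of both phenols (DMAP for the chelated 5-OH) gives acetates that carry no hydridic C–H bond and mask the phenols, which would otherwise quench the photocatalyst and undergo nickel-catalysed O-arylation in step 8.

Step 5
Reactants: 10 4-bromophenol
Product: 11 4-bromo-2-iodophenol
Conditions: NIS (1.0 equiv), TsOH·H2O (10 mol%), MeCN, rt
Reagents that add atoms: N-iodosuccinimide, O=C1CCC(=O)N1I
Why: Electrophilic aromatic iodination occurs ortho to the hydroxyl because the para position is blocked by bromine, and one equivalent of NIS limits it to mono-iodination.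

Step 6
Reactants: 11 4-bromo-2-iodophenol
Product: 12 4-bromo-2-iodophenyl acetate
Conditions: Ac2O, pyridine, DMAP (cat.), CH2Cl2, 0 °C to rt
Reagents that add atoms: acetic anhydride, CC(=O)OC(C)=O
Why: Acetylation protects the phenol for the Ullmann coupling and for the hydrogen-atom-transfer step with the same group used on ring A, so that one operation removes all of them at the end.

Step 7
Reactants: 12 4-bromo-2-iodophenyl acetate (two molecules)
Product: 13 5,5'-dibromobiphenyl-2,2'-diyl diacetate
Conditions: activated Cu powder (3 equiv), DMF, 120 °C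
Reagents that add atoms: none
Why: Ullmann reductive homocoupling at zerovalent copper takes place at the weaker C–I bond below the temperature at which the C–Br bond reacts, giving the symmetric 2,2'-diacetoxybiaryl with both bromides intact.

Step 8
Reactants: 9 5,7-diacetoxychroman-4-one (6 equiv, excess recovered); 13 5,5'-dibromobiphenyl-2,2'-diyl diacetate
Product: 15 5,5'-bis[(2S)-5,7-diacetoxy-4-oxochroman-2-yl]biphenyl-2,2'-diyl diacetate, via monoarylated bromide 14 (not isolated)
Conditions: (n-Bu4N)4[W10O32] (4 mol%), NiBr2(dme) (20 mol%), chiral 4,4'-dibenzyl-2,2'-bi(2-oxazoline) (24 mol%, the enantiomer that gives 2S), K2HPO4 (3 equiv), acetone/MeCN, 390 nm LEDs, 5 °C, 48 h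
Reagents that add atoms: none
Why: Proposed new method: excited decatungstate abstracts the hydridic C2–H of 9 (alpha to the ring oxygen and beta to the ketone, whereas the C3–H and acetyl C–H bonds are polarity-mismatched), the C2 radical is captured by the chiral aryl complex of divalent nickel formed from each C–Br bond of 13, and C–C reductive elimination from the trivalent nickel intermediate sets each C2 centre under ligand control (the ligand enantiomer giving 2S is fixed in a model run with 4-bromophenyl acetate against (S)-naringenin triacetate; the two sites are independent, so the Horeau effect raises the ee of the (S,S) product and the meso isomer is removed by chromatography), the closest known reaction type being decatungstate/nickel C(sp3)–H arylation with aryl bromides and its enantioselective photo-HAT/nickel variants for alpha-oxy C–H bonds of cyclic ethers.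

Step 9
Reactants: 15 5,5'-bis[(2S)-5,7-diacetoxy-4-oxochroman-2-yl]biphenyl-2,2'-diyl diacetate
Product: 18 5-[(2R,3R)-5,7-diacetoxy-3-hydroxy-4-oxochroman-2-yl]-5'-[(2S)-5,7-diacetoxy-4-oxochroman-2-yl]biphenyl-2,2'-diyl diacetate, via silyl enol ether 16 (not isolated), via silyloxy epoxide 17 (not isolated)
Conditions: TMSOTf (1.05 equiv), Et3N (1.5 equiv), CH2Cl2, −20 °C; solvent switch; dimethyldioxirane (1.2 equiv), acetone, −40 to 0 °C; then 10% aq. citric acid, THF, rt; recovered 15 recycled
Reagents that add atoms: trimethylsilyl triflate, C[Si](C)(C)OS(=O)(=O)C(F)(F)F (silyl group only in 16 and 17); dimethyldioxirane, CC1(C)OO1 (the C3 oxygen)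
Why: Rubottom oxidation, in which soft enolisation silylates on average one of the two identical, non-communicating ketones (statistical, so conversion is held near half, about 50% of 18 per pass is the ceiling, and 15 is recycled) and dimethyldioxirane epoxidises the enol ether on the face anti to the 2-aryl group, so that after acid hydrolysis the 3-OH is trans to the aryl group, i.e. (2R,3R) with C2 untouched (its descriptor changes only through the CIP priorities).

Step 10
Reactants: 18 5-[(2R,3R)-5,7-diacetoxy-3-hydroxy-4-oxochroman-2-yl]-5'-[(2S)-5,7-diacetoxy-4-oxochroman-2-yl]biphenyl-2,2'-diyl diacetate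
Product: 19 5-[(2R,3R)-3,5,7-trihydroxy-4-oxochroman-2-yl]-5'-[(2S)-5,7-dihydroxy-4-oxochroman-2-yl]biphenyl-2,2'-diol (CNP0201582.1)
Conditions: HCl (1.25 M in MeOH), MeOH/THF, 0 °C to rt, 24 h
Reagents that add atoms: none
Why: Acid-catalysed transesterification (methanolysis) removes all six phenolic acetates as methyl acetate without base, so the flavanone C2 centre (base-labile through ring opening to the chalcone) and the dihydroflavonol C2/C3 centres are not epimerised.

**Compound list**
1 | resorcinol | Oc1cccc(O)c1 | starting material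
2 | 1,3-bis(tert-butyldimethylsilyloxy)benzene | CC(C)(C)[Si](C)(C)Oc1cccc(O[Si](C)(C)C(C)(C)C)c1 | intermediate
3 | 2-[3,5-bis(tert-butyldimethylsilyloxy)phenyl]-4,4,5,5-tetramethyl-1,3,2-dioxaborolane | CC(C)(C)[Si](C)(C)Oc1cc(O[Si](C)(C)C(C)(C)C)cc(c1)B1OC(C)(C)C(C)(C)O1 | intermediate (not isolated)
4 | 3,5-bis(tert-butyldimethylsilyloxy)phenol | CC(C)(C)[Si](C)(C)Oc1cc(O)cc(O[Si](C)(C)C(C)(C)C)c1 | intermediate
5 | 3-chloropropanoic acid | OC(=O)CCCl | starting material
6 | phloroglucinol (benzene-1,3,5-triol) | Oc1cc(O)cc(O)c1 | intermediate (not isolated)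
7 | 3-chloro-1-(2,4,6-trihydroxyphenyl)propan-1-one | O=C(CCCl)c1c(O)cc(O)cc1O | intermediate (not isolated)
8 | 5,7-dihydroxychroman-4-one | O=C1CCOc2cc(O)cc(O)c12 | intermediate
9 | 5,7-diacetoxychroman-4-one (4-oxochromane-5,7-diyl diacetate) | CC(=O)Oc1cc(OC(C)=O)c2C(=O)CCOc2c1 | intermediate
10 | 4-bromophenol | Oc1ccc(Br)cc1 | starting material
11 | 4-bromo-2-iodophenol | Oc1ccc(Br)cc1I | intermediate
12 | 4-bromo-2-iodophenyl acetate | CC(=O)Oc1ccc(Br)cc1I | intermediate
13 | 5,5'-dibromobiphenyl-2,2'-diyl diacetate | CC(=O)Oc1ccc(Br)cc1-c1cc(Br)ccc1OC(C)=O | intermediate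
14 | 5-bromo-5'-[(2S)-5,7-diacetoxy-4-oxochroman-2-yl]biphenyl-2,2'-diyl diacetate | O=C1C[C@@H](c2ccc(OC(C)=O)c(-c3cc(Br)ccc3OC(C)=O)c2)Oc2cc(OC(C)=O)cc(OC(C)=O)c21 | intermediate (not isolated)
15 | 5,5'-bis[(2S)-5,7-diacetoxy-4-oxochroman-2-yl]biphenyl-2,2'-diyl diacetate | O=C1C[C@@H](c2ccc(OC(C)=O)c(-c3cc([C@H]4Oc5cc(OC(C)=O)cc(OC(C)=O)c5C(=O)C4)ccc3OC(C)=O)c2)Oc2cc(OC(C)=O)cc(OC(C)=O)c21 | intermediate
16 | 5-[(2S)-5,7-diacetoxy-4-(trimethylsilyloxy)-2H-chromen-2-yl]-5'-[(2S)-5,7-diacetoxy-4-oxochroman-2-yl]biphenyl-2,2'-diyl diacetate | O=C1C[C@@H](c2ccc(OC(C)=O)c(-c3cc([C@H]4Oc5cc(OC(C)=O)cc(OC(C)=O)c5C(O[Si](C)(C)C)=C4)ccc3OC(C)=O)c2)Oc2cc(OC(C)=O)cc(OC(C)=O)c21 | intermediate (not isolated)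
17 | 3,4-epoxide of 16 (oxirane oxygen anti to the 2-aryl group, trimethylsilyloxy kept at C4, both C2 centres as in 15) | O=C1C[C@@H](c2ccc(OC(C)=O)c(-c3cc([C@H]4Oc5cc(OC(C)=O)cc(OC(C)=O)c5[C@]6(O[Si](C)(C)C)O[C@H]46)ccc3OC(C)=O)c2)Oc2cc(OC(C)=O)cc(OC(C)=O)c21 | intermediate (not isolated)
18 | 5-[(2R,3R)-5,7-diacetoxy-3-hydroxy-4-oxochroman-2-yl]-5'-[(2S)-5,7-diacetoxy-4-oxochroman-2-yl]biphenyl-2,2'-diyl diacetate | O=C1C[C@@H](c2ccc(OC(C)=O)c(-c3cc([C@H]4Oc5cc(OC(C)=O)cc(OC(C)=O)c5C(=O)[C@@H]4O)ccc3OC(C)=O)c2)Oc2cc(OC(C)=O)cc(OC(C)=O)c21 | intermediate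
19 | 5-[(2R,3R)-3,5,7-trihydroxy-4-oxochroman-2-yl]-5'-[(2S)-5,7-dihydroxy-4-oxochroman-2-yl]biphenyl-2,2'-diol, i.e. (2S)-naringenin-(3'→3''')-(2R,3R)-aromadendrin | O=C1C[C@@H](c2ccc(O)c(-c3cc([C@H]4Oc5cc(O)cc(O)c5C(=O)[C@@H]4O)ccc3O)c2)Oc2cc(O)cc(O)c21 | target

**Step count and risks**

Total steps: 10. Longest linear sequence: 7 (steps 1–4, then 8–10); the biaryl branch is steps 5–7.

Risk 1, step 8. The hydrogen-atom abstraction site on 9, the enantiocontrol at an alpha-aryloxy, beta-keto radical, the two-fold coupling and the lability of the new benzylic C2–H are all untested together. The fallback leaves the radical manifold for an asymmetric conjugate addition. It sets out from 9 and 13. Dehydrogenation of 9 (IBX, DMSO, 80 °C) gives 5,7-diacetoxy-4H-chromen-4-one F1. Miyaura borylation of 13 (B2pin2, PdCl2(dppf), KOAc, dioxane, 90 °C) gives 5,5'-bis(4,4,5,5-tetramethyl-1,3,2-dioxaborolan-2-yl)biphenyl-2,2'-diyl diacetate F2, and cleavage of the pinacol esters (NaIO4, aq. HCl, THF) gives 2,2'-diacetoxybiphenyl-5,5'-diyldiboronic acid F3. Two-fold enantioselective 1,4-addition of F3 to F1 (Pd(OCOCF3)2, the t-BuPyOx enantiomer that gives 2S, NH4PF6, H2O, 1,2-dichloroethane, 60 °C) then comes back to the route at 15.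

Risk 2, step 9. The mono-oxidation is statistical (about half per pass at best) and needs separation of 15, 18 and the bis-hydroxylated by-product. The fallback differentiates the halves before the second C–C bond is made. It sets out from 9 and 13. The step 8 coupling is stopped at about 40% conversion of 13 and the monoarylated bromide 14 is isolated (13 recycled). Complete Rubottom oxidation of its single ketone (conditions of step 9 with excess reagents) gives 5-bromo-5'-[(2R,3R)-5,7-diacetoxy-3-hydroxy-4-oxochroman-2-yl]biphenyl-2,2'-diyl diacetate F4. Acetylation (Ac2O, pyridine, DMAP) gives 5-bromo-5'-[(2R,3R)-3,5,7-triacetoxy-4-oxochroman-2-yl]biphenyl-2,2'-diyl diacetate F5, whose C3–H is no longer a carbinol C–H. A second photo-HAT/nickel arylation of 9 with F5 under the step 8 conditions gives 5-[(2R,3R)-3,5,7-triacetoxy-4-oxochroman-2-yl]-5'-[(2S)-5,7-diacetoxy-4-oxochroman-2-yl]biphenyl-2,2'-diyl diacetate F6. Methanolysis under the step 10 conditions (longer time for the 3-acetate) comes back to the route at 19.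

Risk 3, step 7. The Ullmann coupling must discriminate C–I from C–Br and spare the aryl acetate at 120 °C. The fallback replaces reductive homocoupling by a cross-coupling and sets out from 12. Iodide-selective Miyaura borylation of 12 (B2pin2, PdCl2(dppf), KOAc, DMSO, 60 °C) gives 4-bromo-2-(4,4,5,5-tetramethyl-1,3,2-dioxaborolan-2-yl)phenyl acetate F7. Iodide-selective Suzuki coupling of F7 with a second equivalent of 12 (Pd(PPh3)4, CsF, dioxane, 70 °C) comes back to the route at 13.

**Further compounds**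
F1 | step 8 | 5,7-diacetoxy-4H-chromen-4-one | O=C1C=COc2cc(OC(C)=O)cc(OC(C)=O)c12
F2 | step 8 | 5,5'-bis(4,4,5,5-tetramethyl-1,3,2-dioxaborolan-2-yl)biphenyl-2,2'-diyl diacetate | CC(=O)Oc1ccc(B2OC(C)(C)C(C)(C)O2)cc1-c1cc(B2OC(C)(C)C(C)(C)O2)ccc1OC(C)=O
F3 | step 8 | 2,2'-diacetoxybiphenyl-5,5'-diyldiboronic acid | CC(=O)Oc1ccc(B(O)O)cc1-c1cc(B(O)O)ccc1OC(C)=O
F4 | step 9 | 5-bromo-5'-[(2R,3R)-5,7-diacetoxy-3-hydroxy-4-oxochroman-2-yl]biphenyl-2,2'-diyl diacetate | CC(=O)Oc1ccc(Br)cc1-c1cc([C@H]2Oc3cc(OC(C)=O)cc(OC(C)=O)c3C(=O)[C@@H]2O)ccc1OC(C)=O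
F5 | step 9 | 5-bromo-5'-[(2R,3R)-3,5,7-triacetoxy-4-oxochroman-2-yl]biphenyl-2,2'-diyl diacetate | CC(=O)Oc1ccc(Br)cc1-c1cc([C@H]2Oc3cc(OC(C)=O)cc(OC(C)=O)c3C(=O)[C@@H]2OC(C)=O)ccc1OC(C)=O
F6 | step 9 | 5-[(2R,3R)-3,5,7-triacetoxy-4-oxochroman-2-yl]-5'-[(2S)-5,7-diacetoxy-4-oxochroman-2-yl]biphenyl-2,2'-diyl diacetate | O=C1C[C@@H](c2ccc(OC(C)=O)c(-c3cc([C@H]4Oc5cc(OC(C)=O)cc(OC(C)=O)c5C(=O)[C@@H]4OC(C)=O)ccc3OC(C)=O)c2)Oc2cc(OC(C)=O)cc(OC(C)=O)c21
F7 | step 7 | 4-bromo-2-(4,4,5,5-tetramethyl-1,3,2-dioxaborolan-2-yl)phenyl acetate | CC(=O)Oc1ccc(Br)cc1B1OC(C)(C)C(C)(C)O1
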